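Time splits each of these flasks in two: the first portion of starting complex meets the whole of the incoming ligand, and the second portion enters after 12 min.

| flask | starting complex | incoming ligand | remark | time |
|---|---|---|---|---|
| grey | 0.15 M (in portions, 2) | 1.2 equiv | run made earlier; portions every 12 min |  |
| green | 0.050 M (in portions, 2) | 1.2 equiv | run made earlier; portions every 12 min |  |
| south-east | 0.10 M (in portions, 2) | 1.20 equiv | the portions of starting complex follow each other after 12 min, the first at the start | 25 min |
| north-east | 0.10 M (in portions, 2) | 2.50 equiv | the portions of starting complex follow each other after 12 min, the first at the start | 25 min |
| north | 0.10 M (in portions, 2) | 0.500 equiv | the portions of starting complex follow each other after 12 min, the first at the start | 25 min |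

| run | time / min | complex with two exchanged / % |
|---|---|---|
| grey | 2.50 | 16.2 |
| grey | 5.00 | 17.6 |
| grey | 8.00 | 18.3 |
| grey | 10.0 | 17.4 |
| grey | 12.0 | 17.4 |
| grey | 15.0 | 17.4 |
| green | 1.33 | 3.0 |
| green | 2.00 | 4.8 |
| green | 3.00 | 7.3 |
| green | 5.00 | 11.3 |
| green | 10.0 | 16.2 |
| green | 15.0 | 20.4 |

(scatter of a reading: 0.5 percentage points)

- which of these holds the largest part of the starting complex at the end of south-east (complex with two exchanged / complex with three exchanged / complex with one exchanged / starting complex)
- which of these holds the largest part of the starting complex at the end of north-east (complex with two exchanged / complex with three exchanged / complex with one exchanged / starting complex)
- which of these holds the largest part of the starting complex at the end of north (complex with two exchanged / complex with three exchanged / complex with one exchanged / starting complex)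
- amount of complex with two exchanged at the end of south-east, in percent of the starting complex charged



I keep a ledger of the incoming ligand, one entry per exchange. In south-east the charge comes to 2.40 equiv on the first portion; I call this the ration, the ligand charged per complex of the first portion. A complex can take 3.00 equiv, which is more than the ration, so the first portion could swallow the whole charge. Incoming ligand is then the limiting reagent, and my large entry is the second portion, 50.0% of the charge, left as starting complex.

Grey and green have the same ration, and if every step is second order, such curves depend on concentration times time. South-east at 12 min has the same product as grey at 8.00 min, so I read 18.3% of complex with two exchanged there. The other 31.7% of the charge in the first portion, if all three-exchanged, would bring the bill to 1.32 equiv, above the 1.20 equiv charged, so part of it must sit lower.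

The correction is what the second portion adds. Grey read 17.4% at 12.0 min and 17.4% at 15.0 min, across its second portion. Green gained 4.2 percentage points from 10.0 min to 15.0 min, a span that begins before its addition at 12 min, and that is less than the 4.9 points it gained from 5.00 min to 10.0 min, so I cannot separate the portion's share from the growth of the first portion. I therefore read no correction from either run and commit to 18.3%, with starting complex leading. North-east has a ration of 5.00 equiv, above what a complex takes, so ligand passes on and I expect complex with three exchanged to lead. North has 1.00 equiv, and I expect starting complex.

The forecast names complex with one exchanged for south-east, complex with two exchanged for north-east and starting complex for north, with 26% of complex with two exchanged in south-east. It reads the flat grey curve as a limit of solubility: “so the cap is a concentration”. We agree on north and differ on the rest.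

The flasks give starting complex in south-east, complex with three exchanged in north-east and starting complex in north, with 19.8% of complex with two exchanged in south-east.

    complex with two exchanged + incoming ligand → leaving ligand + complex with three exchanged (k = 2.40 /M/min)
    starting complex + incoming ligand → leaving ligand + complex with one exchanged (k = 2.80 /M/min)
    complex with one exchanged + incoming ligand → leaving ligand + complex with two exchanged (k = 7.60 /M/min)

South-east's ration of 2.40 equiv ended with 46.1% as starting complex, close to the half the ledger put there. The neighbour of south-east charged with 4.80 equiv has a ration of 9.60 equiv, above the 3.00 equiv a complex takes. Its whole charge of starting complex, fully exchanged, therefore costs 3.00 equiv out of 4.80 equiv, and the ledger leaves 37.5% of the incoming ligand unspent. That neighbour ends with 37.6% of its incoming ligand left and 99.4% as complex with three exchanged.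

(The data are simulated with constants of no real substance; the scatter is artificial.)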